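Ring A of the dihydrobenzofuran is built, not bought. Its adjacent oxygens, O1 on C7a and the methoxy oxygen on C7, mark an alkynyl ether (C7a≡C7) fused to a furan that supplies C3a, C4, C5 and C6 and passes its own oxygen to C7. A gold-catalysed furan–ynol ether cycloisomerization therefore forms C3a–C7a, C6–C7 and C7–O at once, closing ring A and the dihydrofuran ring around two stereocentres set earlier by an auxiliary-controlled syn aldol. The precursor is an acyclic secondary ethynyl ether whose carbinol carbon bears ring B and whose neighbouring carbon bears a silyloxymethyl group and a 4-(silyloxymethyl)furan-2-yl group.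

Key step: step 10

Remark on the chemistry: both primary hydroxyls are carried as triisopropylsilyl ethers, which resist base-induced oxygen-to-oxygen migration in step 8 better than smaller silyl groups; the furan keeps its deactivating ester until the aldol is done; 1 and 2 are taken as catalogue items; alkynyl ether 16 is never warmed above room temperature.

Step 1
Reactants: 1 methyl 5-bromofuran-3-carboxylate; 2 (2-tert-butoxy-2-oxoethyl)zinc chloride (0.5 M in Et2O)
Product: 3 tert-butyl 2-[4-(methoxycarbonyl)furan-2-yl]acetate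
Conditions: Pd2(dba)3 (2.5 mol %), XPhos (10 mol %), THF, 60 °C
Reagents that add atoms: none
Why: Negishi coupling of a Reformatsky-type zinc enolate, in which zerovalent palladium inserts readily into the C–Br bond of the electron-poor 2-bromofuran and the mild zinc reagent leaves both esters alone.

Step 2
Reactants: 3 tert-butyl 2-[4-(methoxycarbonyl)furan-2-yl]acetate
Product: 4 2-[4-(methoxycarbonyl)furan-2-yl]acetic acid
Conditions: TFA, CH2Cl2, rt
Reagents that add atoms: none
Why: Acidolysis of the tert-butyl ester by E1 loss of isobutene should spare the methyl ester and the furan, which its ester deactivates towards acid.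

Step 3
Reactants: 4 2-[4-(methoxycarbonyl)furan-2-yl]acetic acid; 5 (R)-4-benzyl-2-oxazolidinone
Product: 7 methyl 5-{2-[(4R)-4-benzyl-2-oxo-1,3-oxazolidin-3-yl]-2-oxoethyl}furan-3-carboxylate, via mixed pivalic anhydride 6 (not isolated)
Conditions: PivCl, Et3N, THF, −20 °C; then 5, LiCl, −20 °C → rt
Reagents that add atoms: none
Why: N-acylation of the oxazolidinone through a mixed anhydride under LiCl/amine activation, where the hindered pivaloyl carbonyl steers attack to the furylacetyl carbonyl and no strong base meets the acidic methylene.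

Step 4
Reactants: 8 3,4-dihydroxy-5-methoxybenzaldehyde
Product: 9 3-methoxy-4,5-bis(methoxymethoxy)benzaldehyde
Conditions: MOMCl, i-Pr2NEt, CH2Cl2, 0 °C → rt
Reagents that add atoms: chloromethyl methyl ether (COCCl)
Why: Williamson-type O-alkylation of both phenols by the reactive chloromethyl ether under amine base, to which the aldehyde is inert.

Step 5
Reactants: 7 methyl 5-{2-[(4R)-4-benzyl-2-oxo-1,3-oxazolidin-3-yl]-2-oxoethyl}furan-3-carboxylate; 9 3-methoxy-4,5-bis(methoxymethoxy)benzaldehyde
Product: 11 (4R)-4-benzyl-3-{(2S,3R)-3-hydroxy-2-[4-(methoxycarbonyl)furan-2-yl]-3-[3-methoxy-4,5-bis(methoxymethoxy)phenyl]propanoyl}-1,3-oxazolidin-2-one, via boron enolate 10 (not isolated)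
Conditions: Bu2BOTf, i-Pr2NEt, CH2Cl2, −78 → 0 °C; then 9, −78 → 0 °C; pH 7 buffer, MeOH, 30% H2O2, 0 °C
Reagents that add atoms: none
Why: Evans syn aldol, in which the (Z)-boron enolate adds through a Zimmerman–Traxler chair on the enolate face left open by the benzyl group of the (R)-auxiliary, so that the 2S and 3R centres (syn) are set together.

Step 6
Reactants: 11 syn aldol adduct (2S,3R)
Product: 12 (1R,2S)-2-[4-(hydroxymethyl)furan-2-yl]-1-[3-methoxy-4,5-bis(methoxymethoxy)phenyl]propane-1,3-diol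
Conditions: LiBH4, THF–MeOH, 0 °C → rt
Reagents that add atoms: none
Why: Borohydride reduction cleaves the imide reductively to the primary alcohol with release of the auxiliary at 0 °C and, on warming, reduces the furan methyl ester as well, without touching either stereocentre.

Step 7
Reactants: 12 (1R,2S)-2-[4-(hydroxymethyl)furan-2-yl]-1-[3-methoxy-4,5-bis(methoxymethoxy)phenyl]propane-1,3-diol
Product: 13 (1R,2S)-1-[3-methoxy-4,5-bis(methoxymethoxy)phenyl]-3-[(triisopropylsilyl)oxy]-2-(4-{[(triisopropylsilyl)oxy]methyl}furan-2-yl)propan-1-ol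
Conditions: TIPSCl (2.3 equiv), imidazole, DMF, 0 °C → rt
Reagents that add atoms: triisopropylsilyl chloride (CC(C)[Si](Cl)(C(C)C)C(C)C)
Why: Imidazole-promoted silylation with the bulky chlorosilane should take only the two primary hydroxyls and leave the hindered secondary benzylic hydroxyl free for the next step.

Step 8
Reactants: 13 bis(triisopropylsilyl) ether with free secondary hydroxyl (1R,2S)
Product: 14 (E)-1,2-dichlorovinyl ether of 13 (OCCl=CHCl on the benzylic carbon; 1R,2S)
Conditions: KH, THF, 0 °C; then Cl2C=CHCl, −40 °C → rt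
Reagents that add atoms: trichloroethylene (ClC=C(Cl)Cl)
Why: Addition of the potassium alkoxide to dichloroacetylene formed in situ (first stage of the trichloroethylene route to ynol ethers) makes the enol ether without a bond to either stereocentre being broken, and the bulky silyl groups and low temperature disfavour silyl transfer to the alkoxide.

Step 9
Reactants: 14 (E)-1,2-dichlorovinyl ether
Product: 16 (1R,2S)-1-(ethynyloxy)-1-[3-methoxy-4,5-bis(methoxymethoxy)phenyl]-3-[(triisopropylsilyl)oxy]-2-(4-{[(triisopropylsilyl)oxy]methyl}furan-2-yl)propane, via lithium acetylide 15 (not isolated)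
Conditions: n-BuLi (2.5 equiv), THF, −78 → −40 °C; then MeOH, −78 °C; cold work-up, used at once
Reagents that add atoms: none
Why: Vinyl deprotonation with β-elimination of LiCl followed by chlorine–lithium exchange (second stage of the same ynol ether synthesis) gives the lithium alkoxyacetylide, and the cold protic quench, which also returns any adventitiously lithiated arene or furan position to C–H, delivers the heat-sensitive terminal alkynyl ether.

Step 10
Reactants: 16 syn-configured furyl ethynyl ether (1R,2S)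
Product: 19 (2R,3S)-2-[3-methoxy-4,5-bis(methoxymethoxy)phenyl]-3,5-bis{[(triisopropylsilyl)oxy]methyl}-2,3-dihydro-1-benzofuran-7-ol, via oxepine 17 (not isolated), via arene oxide 18 (not isolated)
Conditions: Ph3PAuNTf2 (5 mol %), CH2Cl2, 4 Å molecular sieves, 0 °C → rt
Reagents that add atoms: none
Why: This is the gold-catalysed furan–yne phenol synthesis, an atom-neutral cycloisomerization whose closest known cases are furans tethered to terminal alkynyl ethers that give 7-hydroxy-2,3-dihydrobenzofurans near room temperature. Cationic monovalent gold polarises the ynol ether so that its oxygen-bearing carbon (future C7a) is attacked by the tether-bearing furan α-carbon (future C3a) in a 5-exo-dig closure, which makes the dihydrofuran ring and a cyclopropyl gold carbenoid. The carbenoid opens to a gold-carbene dienal whose aldehyde oxygen adds to the carbene carbon (future C7) to give oxepine 17, and 6π electrocyclisation of 17 forms C6–C7 and so closes ring A as arene oxide 18. The oxide opens by C6–O cleavage because the resulting cyclohexadienyl cation carries charge on C7a, where O1 stabilises it, whereas C7–O cleavage would gain nothing from O1; the hydroxyl therefore stays on C7. No stereocentre is created and no bond to C2 or C3 is broken, so under these near-neutral conditions the syn precursor can only give the trans product. Chemoselectivity for the furan over ring B as the nucleophile follows from the higher nucleophilicity of the dialkylfuran and the five-membered transition state, and molecular sieves keep the ynol ether from being hydrated.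

Step 11
Reactants: 19 trans-7-hydroxy-2,3-dihydrobenzofuran (2R,3S)
Product: 20 (2R,3S)-7-methoxy-2-[3-methoxy-4,5-bis(methoxymethoxy)phenyl]-3,5-bis{[(triisopropylsilyl)oxy]methyl}-2,3-dihydro-1-benzofuran
Conditions: MeI, K2CO3, DMF, rt
Reagents that add atoms: iodomethane (CI)
Why: Williamson O-methylation of the only free phenol under mild carbonate base, to which the silyl and methoxymethyl ethers are stable.

Step 12
Reactants: 20 7-methyl ether (2R,3S)
Product: 21 [(2R,3S)-7-methoxy-2-[3-methoxy-4,5-bis(methoxymethoxy)phenyl]-2,3-dihydro-1-benzofuran-3,5-diyl]dimethanol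
Conditions: TBAF, THF, 0 °C → rt
Reagents that add atoms: none
Why: Fluoride-driven desilylation (strong Si–F bond) should remove both triisopropylsilyl groups and leave the acid-labile methoxymethyl ethers in place.

Step 13
Reactants: 21 diol (2R,3S)
Product: 22 (2R,3S)-3-(hydroxymethyl)-7-methoxy-2-[3-methoxy-4,5-bis(methoxymethoxy)phenyl]-2,3-dihydro-1-benzofuran-5-carbaldehyde
Conditions: MnO2 (activated, excess), CH2Cl2, rt
Reagents that add atoms: none
Why: Chemoselective MnO2 oxidation, which should convert only the benzylic alcohol on ring A to the aldehyde and leave the saturated primary alcohol on C3 and the masked catechol alone.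

Step 14
Reactants: 22 C5 aldehyde (2R,3S); 23 (triphenylphosphoranylidene)acetaldehyde
Product: 24 (E)-3-[(2R,3S)-3-(hydroxymethyl)-7-methoxy-2-[3-methoxy-4,5-bis(methoxymethoxy)phenyl]-2,3-dihydro-1-benzofuran-5-yl]prop-2-enal
Conditions: 23 (1.3 equiv), toluene, 80 °C
Reagents that add atoms: none
Why: Wittig olefination with a stabilised formylmethylene ylide should give the (E)-enal, with a small excess of ylide and moderate temperature limiting a second homologation and the free primary alcohol being tolerated.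

Step 15
Reactants: 24 bis(methoxymethyl) ether of cassyformin
Product: 25 cassyformin, (E)-3-[(2R,3S)-2-(3,4-dihydroxy-5-methoxyphenyl)-3-(hydroxymethyl)-7-methoxy-2,3-dihydro-1-benzofuran-5-yl]prop-2-enal
Conditions: 2 M aq. HCl, THF (degassed), 40 °C
Reagents that add atoms: none
Why: Acid-catalysed hydrolysis of the two aryl methoxymethyl acetals frees the catechol, and aqueous THF without an alcohol cosolvent should avoid acetal formation or conjugate addition at the enal and be mild enough for the benzylic C2–O1 ether.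

Compound list

1 | methyl 5-bromofuran-3-carboxylate | COC(=O)c1coc(Br)c1 | starting material
2 | (2-tert-butoxy-2-oxoethyl)zinc chloride | CC(C)(C)OC(=O)C[Zn]Cl | starting material
3 | tert-butyl 2-[4-(methoxycarbonyl)furan-2-yl]acetate | COC(=O)c1coc(CC(=O)OC(C)(C)C)c1 | intermediate
4 | 2-[4-(methoxycarbonyl)furan-2-yl]acetic acid | COC(=O)c1coc(CC(=O)O)c1 | intermediate
5 | (R)-4-benzyl-2-oxazolidinone | O=C1N[C@H](Cc2ccccc2)CO1 | starting material
6 | mixed anhydride of 4 and pivalic acid (not isolated) | COC(=O)c1coc(CC(=O)OC(=O)C(C)(C)C)c1 | intermediate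
7 | methyl 5-{2-[(4R)-4-benzyl-2-oxo-1,3-oxazolidin-3-yl]-2-oxoethyl}furan-3-carboxylate | COC(=O)c1coc(CC(=O)N2[C@H](Cc3ccccc3)COC2=O)c1 | intermediate
8 | 3,4-dihydroxy-5-methoxybenzaldehyde | COc1cc(C=O)cc(O)c1O | starting material
9 | 3-methoxy-4,5-bis(methoxymethoxy)benzaldehyde | COCOc1cc(C=O)cc(OC)c1OCOC | intermediate
10 | (Z)-dibutylboron enolate of 7 (not isolated) | CCCCB(CCCC)O/C(=C\c1cc(C(=O)OC)co1)N1[C@H](Cc2ccccc2)COC1=O | intermediate
11 | (4R)-4-benzyl-3-{(2S,3R)-3-hydroxy-2-[4-(methoxycarbonyl)furan-2-yl]-3-[3-methoxy-4,5-bis(methoxymethoxy)phenyl]propanoyl}-1,3-oxazolidin-2-one | COc1cc([C@H](O)[C@H](C(=O)N2[C@H](Cc3ccccc3)COC2=O)c2cc(C(=O)OC)co2)cc(OCOC)c1OCOC | intermediate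
12 | (1R,2S)-2-[4-(hydroxymethyl)furan-2-yl]-1-[3-methoxy-4,5-bis(methoxymethoxy)phenyl]propane-1,3-diol | COc1cc([C@H](O)[C@H](CO)c2cc(CO)co2)cc(OCOC)c1OCOC | intermediate
13 | (1R,2S)-1-[3-methoxy-4,5-bis(methoxymethoxy)phenyl]-3-[(triisopropylsilyl)oxy]-2-(4-{[(triisopropylsilyl)oxy]methyl}furan-2-yl)propan-1-ol | COc1cc([C@H](O)[C@H](CO[Si](C(C)C)(C(C)C)C(C)C)c2cc(CO[Si](C(C)C)(C(C)C)C(C)C)co2)cc(OCOC)c1OCOC | intermediate
14 | (E)-1,2-dichlorovinyl ether of 13 (1R,2S) | COc1cc([C@H](O/C(Cl)=C\Cl)[C@H](CO[Si](C(C)C)(C(C)C)C(C)C)c2cc(CO[Si](C(C)C)(C(C)C)C(C)C)co2)cc(OCOC)c1OCOC | intermediate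
15 | lithium acetylide of 16 (not isolated) | COc1cc([C@H](OC#C[Li])[C@H](CO[Si](C(C)C)(C(C)C)C(C)C)c2cc(CO[Si](C(C)C)(C(C)C)C(C)C)co2)cc(OCOC)c1OCOC | intermediate
16 | (1R,2S)-1-(ethynyloxy)-1-[3-methoxy-4,5-bis(methoxymethoxy)phenyl]-3-[(triisopropylsilyl)oxy]-2-(4-{[(triisopropylsilyl)oxy]methyl}furan-2-yl)propane | COc1cc([C@H](OC#C)[C@H](CO[Si](C(C)C)(C(C)C)C(C)C)c2cc(CO[Si](C(C)C)(C(C)C)C(C)C)co2)cc(OCOC)c1OCOC | intermediate
17 | oxepine valence isomer (seven-membered ring O–C7=C7a–C3a=C4–C5=C6 fused to the dihydrofuran; 2R,3S; not isolated) | COc1cc([C@@H]2OC3=COC=C(CO[Si](C(C)C)(C(C)C)C(C)C)C=C3[C@H]2CO[Si](C(C)C)(C(C)C)C(C)C)cc(OCOC)c1OCOC | intermediate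
18 | 6,7-arene oxide of 19 (2R,3S; epoxide face not defined; not isolated) | COc1cc([C@@H]2OC3=C(C=C(CO[Si](C(C)C)(C(C)C)C(C)C)C4OC43)[C@H]2CO[Si](C(C)C)(C(C)C)C(C)C)cc(OCOC)c1OCOC | intermediate
19 | (2R,3S)-2-[3-methoxy-4,5-bis(methoxymethoxy)phenyl]-3,5-bis{[(triisopropylsilyl)oxy]methyl}-2,3-dihydro-1-benzofuran-7-ol | COc1cc([C@@H]2Oc3c(O)cc(CO[Si](C(C)C)(C(C)C)C(C)C)cc3[C@H]2CO[Si](C(C)C)(C(C)C)C(C)C)cc(OCOC)c1OCOC | intermediate
20 | (2R,3S)-7-methoxy-2-[3-methoxy-4,5-bis(methoxymethoxy)phenyl]-3,5-bis{[(triisopropylsilyl)oxy]methyl}-2,3-dihydro-1-benzofuran | COc1cc([C@@H]2Oc3c(OC)cc(CO[Si](C(C)C)(C(C)C)C(C)C)cc3[C@H]2CO[Si](C(C)C)(C(C)C)C(C)C)cc(OCOC)c1OCOC | intermediate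
21 | [(2R,3S)-7-methoxy-2-[3-methoxy-4,5-bis(methoxymethoxy)phenyl]-2,3-dihydro-1-benzofuran-3,5-diyl]dimethanol | COc1cc([C@@H]2Oc3c(OC)cc(CO)cc3[C@H]2CO)cc(OCOC)c1OCOC | intermediate
22 | (2R,3S)-3-(hydroxymethyl)-7-methoxy-2-[3-methoxy-4,5-bis(methoxymethoxy)phenyl]-2,3-dihydro-1-benzofuran-5-carbaldehyde | COc1cc([C@@H]2Oc3c(OC)cc(C=O)cc3[C@H]2CO)cc(OCOC)c1OCOC | intermediate
23 | (triphenylphosphoranylidene)acetaldehyde | O=CC=P(c1ccccc1)(c1ccccc1)c1ccccc1 | starting material
24 | (E)-3-[(2R,3S)-3-(hydroxymethyl)-7-methoxy-2-[3-methoxy-4,5-bis(methoxymethoxy)phenyl]-2,3-dihydro-1-benzofuran-5-yl]prop-2-enal | COc1cc([C@@H]2Oc3c(OC)cc(/C=C/C=O)cc3[C@H]2CO)cc(OCOC)c1OCOC | intermediate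
25 | cassyformin, (E)-3-[(2R,3S)-2-(3,4-dihydroxy-5-methoxyphenyl)-3-(hydroxymethyl)-7-methoxy-2,3-dihydro-1-benzofuran-5-yl]prop-2-enal | COc1cc([C@@H]2Oc3c(OC)cc(/C=C/C=O)cc3[C@H]2CO)cc(O)c1O | target

Total step count: 15. Longest linear sequence: 14 steps (steps 1–3 and 5–15, from 1 to 25); step 4 prepares aldehyde 9 on the side.

Steps most likely to fail

Step 10 (gold cycloisomerization). What may go wrong: the activated ynol ether is hydrated, its benzylic C–O bond ionises, or ring B adds to it before the furan has closed the five-membered ring. The fallback brings ring A in as a ready-made benzene and drops the benzannulation; it sets out from 2, 5 and 9 and comes back at 20. Commercial methyl 3-bromo-4-hydroxy-5-methoxybenzoate is O-benzylated (BnBr, K2CO3, DMF) to methyl 4-benzyloxy-3-bromo-5-methoxybenzoate F1. Negishi coupling with 2 under the conditions of step 1 should give the tert-butyl arylacetate F2, and acidolysis (TFA, CH2Cl2) the arylacetic acid F3. Acylation of 5 as in step 3 gives imide F4, whose boron syn aldol with 9 as in step 5 should give adduct F5 with the same sense of induction. LiBH4 then gives triol F6 and TIPSCl/imidazole the bis-silyl ether F7. Hydrogenolysis (H2, Pd/C, EtOAc) frees phenol F8. Lewis-acid cycloetherification (BF3·OEt2, CH2Cl2, −40 °C) through the p-alkoxybenzylic cation should close the dihydrofuran ring trans to the fixed C3 centre and give 20 directly, with the C7 methoxy group already in place.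

Step 8 (capture of the alkoxide by dichloroacetylene). What may go wrong: silyl transfer from the neighbouring primary oxygen to the potassium alkoxide, or other base-induced scrambling, before the alkoxide is trapped. The fallback introduces the two alkyne carbons through a formate, so no free alkoxide is ever formed; it sets out from 13 and comes back at 16. Formylation (acetic formic anhydride, pyridine, 0 °C) gives formate F9. Dichloromethylenation of the formate carbonyl (PPh3, CCl4, THF, 60 °C) gives the 2,2-dichlorovinyl ether F10. n-BuLi (THF, −78 °C) should convert F10 through the same lithium acetylide 15, and a methanol quench gives 16.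

Step 14 (formyl olefination). What may go wrong: the product enal is olefinated a second time by the ylide, or conversion stalls when the ylide is kept short to prevent this. The fallback introduces the two-carbon unit at the ester oxidation level; it sets out from 22 and comes back at 24. Wittig reaction with ethyl (triphenylphosphoranylidene)acetate (toluene, 80 °C) gives the ethyl (E)-cinnamate F11, which cannot react further. DIBAL-H (CH2Cl2, −78 °C) gives allylic alcohol F12, and MnO2 (CH2Cl2, rt) should oxidise only the allylic hydroxyl to give 24.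

Further compounds

F1 | step 10 | methyl 4-benzyloxy-3-bromo-5-methoxybenzoate | COC(=O)c1cc(Br)c(OCc2ccccc2)c(OC)c1
F2 | step 10 | methyl 4-benzyloxy-3-(2-tert-butoxy-2-oxoethyl)-5-methoxybenzoate | COC(=O)c1cc(CC(=O)OC(C)(C)C)c(OCc2ccccc2)c(OC)c1
F3 | step 10 | 2-[2-benzyloxy-3-methoxy-5-(methoxycarbonyl)phenyl]acetic acid | COC(=O)c1cc(CC(=O)O)c(OCc2ccccc2)c(OC)c1
F4 | step 10 | methyl 3-{2-[(4R)-4-benzyl-2-oxo-1,3-oxazolidin-3-yl]-2-oxoethyl}-4-benzyloxy-5-methoxybenzoate | COC(=O)c1cc(CC(=O)N2[C@H](Cc3ccccc3)COC2=O)c(OCc2ccccc2)c(OC)c1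
F5 | step 10 | (4R)-4-benzyl-3-{(2R,3R)-2-[2-benzyloxy-3-methoxy-5-(methoxycarbonyl)phenyl]-3-hydroxy-3-[3-methoxy-4,5-bis(methoxymethoxy)phenyl]propanoyl}-1,3-oxazolidin-2-one | COc1cc([C@H](O)[C@H](C(=O)N2[C@H](Cc3ccccc3)COC2=O)c2cc(C(=O)OC)cc(OC)c2OCc2ccccc2)cc(OCOC)c1OCOC
F6 | step 10 | (1R,2S)-2-[2-benzyloxy-5-(hydroxymethyl)-3-methoxyphenyl]-1-[3-methoxy-4,5-bis(methoxymethoxy)phenyl]propane-1,3-diol | COc1cc([C@H](O)[C@H](CO)c2cc(CO)cc(OC)c2OCc2ccccc2)cc(OCOC)c1OCOC
F7 | step 10 | (1R,2S)-2-(2-benzyloxy-3-methoxy-5-{[(triisopropylsilyl)oxy]methyl}phenyl)-1-[3-methoxy-4,5-bis(methoxymethoxy)phenyl]-3-[(triisopropylsilyl)oxy]propan-1-ol | COc1cc([C@H](O)[C@H](CO[Si](C(C)C)(C(C)C)C(C)C)c2cc(CO[Si](C(C)C)(C(C)C)C(C)C)cc(OC)c2OCc2ccccc2)cc(OCOC)c1OCOC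
F8 | step 10 | 2-{(1S,2R)-2-hydroxy-2-[3-methoxy-4,5-bis(methoxymethoxy)phenyl]-1-{[(triisopropylsilyl)oxy]methyl}ethyl}-6-methoxy-4-{[(triisopropylsilyl)oxy]methyl}phenol | COc1cc([C@H](O)[C@H](CO[Si](C(C)C)(C(C)C)C(C)C)c2cc(CO[Si](C(C)C)(C(C)C)C(C)C)cc(OC)c2O)cc(OCOC)c1OCOC
F9 | step 8 | formate ester of 13 (1R,2S) | COc1cc([C@H](OC=O)[C@H](CO[Si](C(C)C)(C(C)C)C(C)C)c2cc(CO[Si](C(C)C)(C(C)C)C(C)C)co2)cc(OCOC)c1OCOC
F10 | step 8 | 2,2-dichlorovinyl ether of 13 (1R,2S) | COc1cc([C@H](OC=C(Cl)Cl)[C@H](CO[Si](C(C)C)(C(C)C)C(C)C)c2cc(CO[Si](C(C)C)(C(C)C)C(C)C)co2)cc(OCOC)c1OCOC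
F11 | step 14 | ethyl (E)-3-[(2R,3S)-3-(hydroxymethyl)-7-methoxy-2-[3-methoxy-4,5-bis(methoxymethoxy)phenyl]-2,3-dihydro-1-benzofuran-5-yl]prop-2-enoate | COc1cc([C@@H]2Oc3c(OC)cc(/C=C/C(=O)OCC)cc3[C@H]2CO)cc(OCOC)c1OCOC
F12 | step 14 | (E)-3-[(2R,3S)-3-(hydroxymethyl)-7-methoxy-2-[3-methoxy-4,5-bis(methoxymethoxy)phenyl]-2,3-dihydro-1-benzofuran-5-yl]prop-2-en-1-ol | COc1cc([C@@H]2Oc3c(OC)cc(/C=C/CO)cc3[C@H]2CO)cc(OCOC)c1OCOC
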